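**Plan**

- Retrosynthesis: the two phenols of target 15 are unmasked last from bis(silyl ether) 14, and the benzene ring of 14 is cut at C1–C2, C3–C4 and C5–C6 (C1 CO2Me, C2 O, C3 prenyl, C4 O, C5 prenyl, C6 phenethyl).
- Enabling feature: donor and acceptor carbons alternate around this ring, so C2–C3 and C4–C5 are the same O–C≡C–prenyl unit and C6–C1 is a phenethyl–C≡C–CO2Me unit, all three lying head to tail.
- Precursors: siloxyalkyne 9 (used twice) and alkynoate 13. Alkyne 9 comes from a lithium ynolate made without chain extension from α-bromo ester 6, itself from Johnson–Claisen ester 4. Alkynoate 13 comes from 4-phenylbut-1-yne and methyl chloroformate.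
- Forward: a three-step branch and a one-step branch converge in a rhodium-catalysed (2+2+2) cycloaddition that forms the only ring made in the route, the benzene ring; double desilylation then gives the target.
- Stereochemistry: the target has no stereocentre and both alkenes carry geminal methyl groups, so nothing needs control; the racemic centre of 6 is erased in the ynolate.

Key step: step 5

Remark: ester 4 and siloxyalkyne 9 have the same six-carbon chain, so the ynolate is generated by ester-dianion cleavage of the α-bromo ester, which keeps the carbon count. A dibromomethyllithium homologation of 4 would add one carbon and give the homoprenyl alkyne, so it is not used.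

**Route**

Step 1
Reactants: 1 2-methylbut-3-en-2-ol; 2 triethyl orthoacetate
Product: 4 ethyl 5-methylhex-4-enoate, via mixed ketene acetal 3 (not isolated)
Conditions: 2 (excess), EtCO2H (cat.), 140 °C, EtOH distilled off
Reagents that add atoms: none
Why: Johnson–Claisen rearrangement, in which acid-catalysed exchange and loss of ethanol give the allyl ketene acetal, whose (3,3)-sigmatropic shift delivers the γ,δ-unsaturated ester with the trisubstituted dimethyl alkene, so no stereocentre or alkene geometry arises.

Step 2
Reactants: 4 ethyl 5-methylhex-4-enoate
Product: 6 ethyl 2-bromo-5-methylhex-4-enoate (racemic), via silyl ketene acetal 5 (not isolated)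
Conditions: LiN(i-Pr)2, THF, −78 °C; Me3SiCl; then NBS, −78 to 0 °C
Reagents that add atoms: N-bromosuccinimide, O=C1CCC(=O)N1Br
Why: α-bromination of an ester through its O-silyl ketene acetal, which is far more nucleophilic toward NBS than the trisubstituted alkene and, being neutral, cannot exchange protons with the product, so monobromination should result.

Step 3
Reactants: 6 ethyl 2-bromo-5-methylhex-4-enoate
Product: 9 [(5-methylhex-4-en-1-yn-1-yl)oxy]tri(propan-2-yl)silane, via lithium bromoenolate 7 (not isolated), via lithium ynolate 8 (not isolated)
Conditions: LiN(SiMe3)2, THF, −78 °C; t-BuLi, −78 to 0 °C; then i-Pr3SiOTf, −78 °C to rt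
Reagents that add atoms: triisopropylsilyl trifluoromethanesulfonate, CC(C)[Si](OS(=O)(=O)C(F)(F)F)(C(C)C)C(C)C
Why: ynolate formation by ester-dianion cleavage (deprotonation, Li/Br exchange, loss of LiOEt) keeps the six-carbon chain, and the bulky silyl triflate is known to trap lithium ynolates on oxygen to give isolable triisopropylsilyl ynol ethers.

Step 4
Reactants: 10 4-phenylbut-1-yne; 11 methyl chloroformate
Product: 13 methyl 5-phenylpent-2-ynoate, via lithium acetylide 12 (not isolated)
Conditions: n-BuLi, THF, −78 °C; then 11, −78 to 0 °C
Reagents that add atoms: none
Why: C-acylation of a lithium acetylide with a chloroformate is the standard entry to alk-2-ynoates, and the low temperature with a slight excess of 11 should suppress a second addition.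

Step 5
Reactants: 9 [(5-methylhex-4-en-1-yn-1-yl)oxy]tri(propan-2-yl)silane (two molecules); 13 methyl 5-phenylpent-2-ynoate
Product: 14 methyl 3,5-bis(3-methylbut-2-en-1-yl)-6-(2-phenylethyl)-2,4-bis{[tri(propan-2-yl)silyl]oxy}benzoate
Conditions: [Rh(cod)2]BF4 (5 mol %), rac-BINAP (5 mol %), H2 then Ar, CH2Cl2, rt; 9 added slowly by syringe pump to 13 and catalyst
Reagents that add atoms: none
Why: Proposed new method: the cationic monovalent rhodium–BINAP fragment, freed from cod by hydrogenation, should take up one molecule of electron-rich 9 and the electron-poor 13 and couple them oxidatively so that the prenyl-bearing carbon of 9 (nucleophilic, β to oxygen) bonds to the phenethyl-bearing β-carbon of 13 (C5–C6), giving a trivalent rhodacyclopentadiene with the metal on C4 and C1. A second molecule of 9 then inserts into the Rh–C4 bond with its prenyl-bearing carbon joining C4 (C3–C4), and the benzene ring closes by reductive elimination of C1–C2 from the seven-membered rhodacycle, an intermolecular three-component (2+2+2) closure of a six-membered carbocycle. The closest known reaction type is the cationic rhodium/bisphosphine-catalysed chemo- and regioselective cross-cyclotrimerization of two electron-rich alkynes with one electron-poor alkyne ester; the union of three unsymmetrical internal alkynes, two of them silyl ynol ethers, to a hexasubstituted benzene has not been shown. No stereocentre is created. The step needs two-to-one cross-selection over homotrimerization of either partner and a head-to-tail sense at all three new bonds; both are meant to follow from the donor–acceptor polarization, since every new bond pairs a carbon β to silyloxy or α to the ester with a carbon bearing silyloxy or β to the ester, and from keeping 9 scarce by slow addition. The neutral aprotic medium should leave the prenyl alkenes, the Si–O bonds and the ester untouched.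

Step 6
Reactants: 14 methyl 3,5-bis(3-methylbut-2-en-1-yl)-6-(2-phenylethyl)-2,4-bis{[tri(propan-2-yl)silyl]oxy}benzoate
Product: 15 methyl 2,4-dihydroxy-3,5-bis(3-methylbut-2-en-1-yl)-6-(2-phenylethyl)benzoate
Conditions: Bu4NF, AcOH, THF, 0 °C
Reagents that add atoms: none
Why: fluoride cleavage of aryl silyl ethers is driven by Si–F bond formation, while the acetic acid buffer protonates the phenoxides as they form and is too weak to cyclise the ortho-prenyl phenols to chromans or to touch the methyl ester.

**Compound list**

1 | 2-methylbut-3-en-2-ol | CC(C)(O)C=C | starting material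
2 | triethyl orthoacetate | CCOC(C)(OCC)OCC | starting material
3 | 3-[(1-ethoxyethenyl)oxy]-3-methylbut-1-ene (mixed ketene acetal) | C=C(OCC)OC(C)(C)C=C | intermediate (not isolated)
4 | ethyl 5-methylhex-4-enoate | CCOC(=O)CCC=C(C)C | intermediate
5 | [(1-ethoxy-5-methylhexa-1,4-dien-1-yl)oxy]trimethylsilane (silyl ketene acetal, enol ether geometry not defined) | CCOC(=CCC=C(C)C)O[Si](C)(C)C | intermediate (not isolated)
6 | ethyl 2-bromo-5-methylhex-4-enoate (racemic) | CCOC(=O)C(Br)CC=C(C)C | intermediate
7 | lithium 2-bromo-1-ethoxy-5-methylhexa-1,4-dien-1-olate (lithium bromoenolate) | [Li+].CCOC([O-])=C(Br)CC=C(C)C | intermediate (not isolated)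
8 | lithium 5-methylhex-4-en-1-yn-1-olate (lithium ynolate) | [Li+].[O-]C#CCC=C(C)C | intermediate (not isolated)
9 | [(5-methylhex-4-en-1-yn-1-yl)oxy]tri(propan-2-yl)silane | CC(C)=CCC#CO[Si](C(C)C)(C(C)C)C(C)C | intermediate
10 | 4-phenylbut-1-yne | C#CCCc1ccccc1 | starting material
11 | methyl chloroformate | COC(=O)Cl | starting material
12 | lithium 4-phenylbut-1-yn-1-ide (lithium acetylide) | [Li+].[C-]#CCCc1ccccc1 | intermediate (not isolated)
13 | methyl 5-phenylpent-2-ynoate | COC(=O)C#CCCc1ccccc1 | intermediate
14 | methyl 3,5-bis(3-methylbut-2-en-1-yl)-6-(2-phenylethyl)-2,4-bis{[tri(propan-2-yl)silyl]oxy}benzoate | COC(=O)c1c(O[Si](C(C)C)(C(C)C)C(C)C)c(CC=C(C)C)c(O[Si](C(C)C)(C(C)C)C(C)C)c(CC=C(C)C)c1CCc1ccccc1 | intermediate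
15 | methyl 2,4-dihydroxy-3,5-bis(3-methylbut-2-en-1-yl)-6-(2-phenylethyl)benzoate | COC(=O)c1c(O)c(CC=C(C)C)c(O)c(CC=C(C)C)c1CCc1ccccc1 | target

**Summary**

Total step count: 6. Longest linear sequence: 5 steps (steps 1, 2, 3, 5, 6); step 4 is the one-step side branch.

Steps most likely to fail:

1. Step 5 (the proposed new method). The siloxyalkyne may homotrimerize or add to the alkynoate in a metal-induced (2+2) sense, the oxidative coupling may take the wrong orientation, or the crowded hexasubstituted ring may fail to close and stall the catalyst. The fallback builds the ring by known chemistry from alkynoate 13. A Diels–Alder reaction with commercial 1-methoxy-1,3-bis(trimethylsilyloxy)buta-1,3-diene (toluene, sealed tube, about 130 °C) should join the unsubstituted diene terminus to the β-carbon of 13. Aromatisation by loss of methanol and acidic desilylation on work-up would give methyl 2,4-dihydroxy-6-(2-phenylethyl)benzoate F1. Its only free ring positions are C3 and C5, so double C-prenylation of its sodium phenoxide with commercial 1-bromo-3-methylbut-2-ene (NaH, toluene, a non-polar medium that favours ortho C-alkylation over O-alkylation) would lead directly to target 15. Compounds 9 and 14 and step 6 are then not needed.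

2. Step 3. The bromoenolate may decompose in a carbenoid manner before Li/Br exchange, the dianion may fragment incompletely, silylation may occur on carbon to give a silylketene, or the ynol ether may hydrolyse during isolation. The fallback reaches the same ynolate by oxidising an acetylide and sets out from alcohol 1. Aqueous HBr (0 °C) should give 1-bromo-3-methylbut-2-ene F2 by allylic transposition. Coupling with HC≡CMgBr under CuCl catalysis in THF would give 5-methylhex-4-en-1-yne F3. Deprotonation with LiN(SiMe3)2 (THF, −78 °C) gives lithium 5-methylhex-4-en-1-yn-1-ide F4, which is oxidised by lithium tert-butyl peroxide (from t-BuOOH and a second equivalent of the amide, −78 to 0 °C) to ynolate 8. Silylation with i-Pr3SiOTf as in step 3 returns to siloxyalkyne 9.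

3. Step 2. Silylation of the ester enolate may occur partly on carbon, NBS may attack the trisubstituted alkene, and incomplete or repeated bromination may give mixtures that are hard to separate. The fallback makes exhaustive bromination the aim and sets out from ester 4. Two successive enolisation–bromination cycles with LiN(i-Pr)2 and BrCCl2CCl2Br (a bromine donor that does not add to alkenes) should give ethyl 2,2-dibromo-5-methylhex-4-enoate F5. Treatment with t-BuLi alone (THF, −78 to 0 °C) would effect double Li/Br exchange and dianion cleavage without any amide base, giving ynolate 8. Silylation with i-Pr3SiOTf rejoins the route at 9.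

**Further compounds**

F1 | step 5 | methyl 2,4-dihydroxy-6-(2-phenylethyl)benzoate | COC(=O)c1c(O)cc(O)cc1CCc1ccccc1
F2 | step 3 | 1-bromo-3-methylbut-2-ene | CC(C)=CCBr
F3 | step 3 | 5-methylhex-4-en-1-yne | CC(C)=CCC#C
F4 | step 3 | lithium 5-methylhex-4-en-1-yn-1-ide | [Li+].[C-]#CCC=C(C)C
F5 | step 2 | ethyl 2,2-dibromo-5-methylhex-4-enoate | CCOC(=O)C(Br)(Br)CC=C(C)C
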